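Start from the amounts. At 1.3 equiv of E, the last readings put D at 5.2 % of the Z charged in alpha and 7.0 % in epsilon, while gamma, with 0.65 equiv, reads 4.2 %. Treat these as plateaus: alpha reads 5.6 % at 1.25 d and 5.2 % at 2.50 d, a gap smaller than the scatter of 0.5 percentage points. So leave the time at 2.0 d and decide on the charge.

| flask | Z | E | remark | time |
|---|---|---|---|---|
| alpha | 0.067 M | 1.3 equiv | run made earlier |  |
| epsilon | 0.15 M | 1.3 equiv | run made earlier |  |
| gamma | 0.10 M | 0.65 equiv | run made earlier |  |
| flask | 0.10 M | 1.30 equiv |  | 2.0 d |

| run | time / d | D / % | Z / % |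
|---|---|---|---|
| alpha | 0.208 | 14.0 | 0 |
| alpha | 0.333 | 9.2 | 0.1 |
| alpha | 0.625 | 4.9 | 0.4 |
| alpha | 1.25 | 5.6 | 0.2 |
| alpha | 2.50 | 5.2 | 0 |
| epsilon | 0.500 | 8.2 | 0 |
| epsilon | 1.04 | 6.4 | 0.2 |
| epsilon | 1.25 | 7.5 | 1.2 |
| epsilon | 2.08 | 7.0 | 0 |
| epsilon | 2.50 | 7.0 | 0.1 |
| gamma | 0.500 | 6.0 | 0 |
| gamma | 1.04 | 3.9 | 0 |
| gamma | 1.25 | 4.3 | 0 |
| gamma | 2.08 | 4.0 | 0.2 |
| gamma | 2.50 | 4.2 | 0.2 |

(standard deviation of a reading: 0.5 percentage points)

- a species is counted by the Z in it: one L counts as two
- given per volume of solution although it is solid: Z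
- what was read earlier has a scatter of 0.5 percentage points, one standard deviation
- on the list of suspects stand: Z <-> X; X + E -> D; 2 X -> L; E -> Q; D <-> J
- at the start none of Z is in solution

- how much D there is at 2.0 d, in percent of the Z charged
- the change that raises the amount of D at 2.0 d, in percent of the Z charged most ("none" if none brings more than 2 percentage points) (dawn / summer / noon / none)
- amount of D at 2.0 d, in percent of the Z charged, after dawn

- dawn: doubling the dissolution coefficient of Z, all else as stated
- summer: doubling the amount of E, all else as stated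
- noon: doubling the solubility of Z, all else as stated

Interpolate in logarithms between alpha and epsilon: with the equivalents of E held, these readings make D go as Z to the power 0.369, which puts the flask at 6.03 % by my reckoning. Then set this value against gamma, charged with the same Z. The E slope, the step in ln D per step in ln E at fixed Z and on the plateau, so that time has dropped out, comes to 0.521; it is an apparent order in E. If the slope holds beyond the charges read, doubling E in the flask adds an estimated 2.6 points, more than the margin of 2 points, though the excess of 0.60 points stands against a scatter of 0.5 points. Double E, and leave dissolution and solubility as they are, since no run so far varies them.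

The forecast gives 6.1 % (5.6 % to 6.6 %), names summer and gives 5.2 % (4.2 % to 6.3 %) after dawn. Its slope is 0.6, steeper than mine, and against noon it says “Higher solubility should also raise X and hurt”.

The flask gives 6.26 % at 2.0 d and 5.92 % after dawn, both inside the forecast's ranges, and the best change is summer.

    Z ⇌ X, rate k1*(cs1 - [X]) while solid is left; crystals form when [X] > cs1 (solubility = 0.0640 M, k = 0.0290 min⁻¹)
    X + E → D (k = 0.0640 M⁻¹ min⁻¹)
    2 X → L (k = 0.170 M⁻¹ min⁻¹)
    E → Q (k = 3.90 × 10⁻⁶ min⁻¹)
    D ⇌ J (K = 6.20, k = 0.00540 min⁻¹)

In this flask D and J relax with a half-life of 0.0768 d, short against 2.0 d. D reads 6.29 % at 1.00 d and 6.26 % at 20.0 d. On the flask's 6.26 %, the E slope of 0.521 gives 2.7 points for doubling E, and the flask gains 2.7 points. On the neighbour charged with 3.20 equiv of E, the slope gives 10.0 %, and that neighbour holds 9.70 %.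

All runs were computed on assumed constants, noise included.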